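**Retrosynthetic overview**
- Disconnect the ester C–O bond last: (S)-18-methylicosan-1-ol (12) plus 2,3-bis(benzyloxy)benzoic acid (15); hydrogenolysis then releases the catechol.
- Disconnect C19–C20 of the alcohol: the ethyl terminus comes from a CH2OTs group and a methyl cuprate.
- Disconnect C16–C17: a Cu-catalysed sp3–sp3 coupling joins a C3 chiral Grignard (from 5) to a C16 bromo-THP ether (7).
- The only stereocentre comes from a lipase (serine hydrolase) desymmetrisation of prochiral 2-methylpropane-1,3-diol; the two CH2O arms are then elaborated in the order that gives (S).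
- No ring is formed: the arene is bought intact, and the THP ring is only a protecting group.

Assumption: 16-bromohexadecan-1-ol is bought as a catalogue compound (otherwise one step from 16-bromohexadecanoic acid with BH3·THF).

**Route**

**Step 1**
Reactants: 1, 2-methylpropane-1,3-diol
Product: 2, (S)-3-hydroxy-2-methylpropyl acetate
Conditions: lipase (Pseudomonas fluorescens lipase, Amano AK, on Celite), vinyl acetate (3 equiv), CHCl3, 25–30 °C; run past the monoacetate maximum (about 40–50% diacetate by GC), filter, chromatograph cold and use at once. The diacetate is recycled to 1 with K2CO3/MeOH.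
Reagents that add atoms: vinyl acetate, CC(=O)OC=C
Why: Lipase-catalysed irreversible transesterification acylates the pro-S hydroxymethyl group of the prochiral diol (enantiotopic-group desymmetrisation), and the minor (R)-monoacetate is acylated faster to the achiral diacetate, which raises the ee of 2 (expected ≥98%).

**Step 2**
Reactants: 2, (S)-3-hydroxy-2-methylpropyl acetate
Product: 3, (R)-3-[(tert-butyldiphenylsilyl)oxy]-2-methylpropyl acetate
Conditions: TBDPSCl, imidazole, CH2Cl2, 0 °C to rt
Reagents that add atoms: TBDPSCl, CC(C)(C)[Si](Cl)(c1ccccc1)c1ccccc1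
Why: Fast silylation of the primary alcohol under mild base locks the two arms as different groups before 1,3-acyl migration can erode the ee; the descriptor changes to R only because CIP priorities change.

**Step 3**
Reactants: 3, (R)-3-[(tert-butyldiphenylsilyl)oxy]-2-methylpropyl acetate
Product: 4, (R)-3-[(tert-butyldiphenylsilyl)oxy]-2-methylpropan-1-ol
Conditions: K2CO3, MeOH, 0 °C to rt
Reagents that add atoms: none
Why: Zemplén-type methanolysis removes the acetate, and the bulky TBDPS ether neither cleaves nor migrates under these conditions; ee is checked here by chiral HPLC or Mosher ester.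

**Step 4**
Reactants: 4, (R)-3-[(tert-butyldiphenylsilyl)oxy]-2-methylpropan-1-ol
Product: 5, (S)-(3-bromo-2-methylpropoxy)(tert-butyl)diphenylsilane
Conditions: CBr4, PPh3, CH2Cl2, 0 °C
Reagents that add atoms: carbon tetrabromide, BrC(Br)(Br)Br
Why: The Appel reaction converts the primary alcohol to the bromide under neutral conditions; the stereocentre is β to the reacting carbon and is untouched.

**Step 5**
Reactants: 6, 16-bromohexadecan-1-ol
Product: 7, 2-[(16-bromohexadecyl)oxy]oxane (racemic at the acetal carbon)
Conditions: 3,4-dihydro-2H-pyran, PPTS (cat.), CH2Cl2, rt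
Reagents that add atoms: 3,4-dihydro-2H-pyran, C1CCOC=C1
Why: Acid-catalysed THP acetal formation masks the hydroxyl without base, so the bromo alcohol cannot self-alkylate, and the acetal tolerates Grignard and cuprate chemistry.

**Step 6**
Reactants: 5, (S)-(3-bromo-2-methylpropoxy)(tert-butyl)diphenylsilane (1.5 equiv, as its Grignard reagent); 7, 2-[(16-bromohexadecyl)oxy]oxane (1.0 equiv)
Product: 8, tert-butyl{[(2R)-2-methyl-19-(oxan-2-yloxy)nonadecyl]oxy}diphenylsilane
Conditions: (i) 5, Mg, cat. BrCH2CH2Br, THF, 45 °C; (ii) add to 7, Li2CuCl4 (4 mol%), NMP (4 equiv), THF, 0 °C to rt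
Reagents that add atoms: none
Why: Kochi/Cahiez Cu-catalysed sp3–sp3 coupling of a primary alkyl Grignard with an unbranched primary bromide is dependable, and the stereocentre is β to magnesium and configurationally unaffected.

**Step 7**
Reactants: 8, tert-butyl{[(2R)-2-methyl-19-(oxan-2-yloxy)nonadecyl]oxy}diphenylsilane
Product: 9, (2R)-2-methyl-19-(oxan-2-yloxy)nonadecan-1-ol
Conditions: TBAF, THF, rt
Reagents that add atoms: none
Why: Fluoride cleaves the Si–O bond selectively, and the THP acetal is inert to fluoride and base.

**Step 8**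
Reactants: 9, (2R)-2-methyl-19-(oxan-2-yloxy)nonadecan-1-ol
Product: 10, (2R)-2-methyl-19-(oxan-2-yloxy)nonadecyl 4-methylbenzenesulfonate
Conditions: TsCl, Et3N, DMAP (cat.), CH2Cl2, 0 °C to rt
Reagents that add atoms: p-toluenesulfonyl chloride, Cc1ccc(cc1)S(Cl)(=O)=O
Why: Standard sulfonylation of a primary alcohol under basic conditions, which the THP ether survives.

**Step 9**
Reactants: 10, (2R)-2-methyl-19-(oxan-2-yloxy)nonadecyl 4-methylbenzenesulfonate
Product: 11, 2-{[(18S)-18-methylicosyl]oxy}oxane
Conditions: Me2CuLi (5 equiv, from MeLi and CuI), Et2O, −30 to 0 °C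
Reagents that add atoms: methyllithium, [Li]C (used as lithium dimethylcuprate)
Why: SN2 displacement of a primary tosylate by a Gilman cuprate turns CH2OTs into the ethyl terminus; the stereocentre is adjacent to, not at, the reacting carbon, so it now reads (S) with no change in geometry.

**Step 10**
Reactants: 11, 2-{[(18S)-18-methylicosyl]oxy}oxane
Product: 12, (S)-18-methylicosan-1-ol
Conditions: TsOH·H2O (cat.), MeOH/CH2Cl2, rt to 40 °C
Reagents that add atoms: none
Why: Acid-catalysed transacetalisation removes the THP group, and nothing else in the saturated chain is acid-sensitive.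

**Step 11**
Reactants: 13, 2,3-dihydroxybenzoic acid
Product: 14, benzyl 2,3-bis(benzyloxy)benzoate
Conditions: BnBr (3.5 equiv), K2CO3, DMF, 60 °C
Reagents that add atoms: benzyl bromide, BrCc1ccccc1
Why: Exhaustive Williamson O-alkylation of both phenols and the carboxylate protects the oxidation-prone catechol.

**Step 12**
Reactants: 14, benzyl 2,3-bis(benzyloxy)benzoate
Product: 15, 2,3-bis(benzyloxy)benzoic acid
Conditions: NaOH (aq), MeOH/THF, reflux; then HCl to pH 2
Reagents that add atoms: sodium hydroxide/water, [Na+].[OH-] (one carboxyl oxygen)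
Why: Saponification cleaves only the benzyl ester, and the aryl benzyl ethers are stable to hydroxide.

**Step 13**
Reactants: 12, (S)-18-methylicosan-1-ol; 15, 2,3-bis(benzyloxy)benzoic acid
Product: 16, (S)-18-methylicosyl 2,3-bis(benzyloxy)benzoate
Conditions: EDC·HCl, DMAP, CH2Cl2, rt
Reagents that add atoms: none
Why: Steglich carbodiimide/DMAP esterification of an unhindered primary alcohol; with the phenols benzylated there is no competing O-acylation or oligomerisation.

**Step 14**
Reactants: 16, (S)-18-methylicosyl 2,3-bis(benzyloxy)benzoate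
Product: 17, Gentiside H, (S)-18-methylicosyl 2,3-dihydroxybenzoate
Conditions: H2 (1 atm), 10% Pd/C, EtOAc/THF, rt
Reagents that add atoms: none
Why: Hydrogenolysis removes both O-benzyl groups under neutral conditions, while the non-benzylic alkyl ester and the remote stereocentre are inert.

**Compound list**
1 | 2-methylpropane-1,3-diol | CC(CO)CO | starting material
2 | (S)-3-hydroxy-2-methylpropyl acetate | CC(=O)OC[C@@H](C)CO | intermediate
3 | (R)-3-[(tert-butyldiphenylsilyl)oxy]-2-methylpropyl acetate | CC(=O)OC[C@@H](C)CO[Si](c1ccccc1)(c1ccccc1)C(C)(C)C | intermediate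
4 | (R)-3-[(tert-butyldiphenylsilyl)oxy]-2-methylpropan-1-ol | OC[C@@H](C)CO[Si](c1ccccc1)(c1ccccc1)C(C)(C)C | intermediate
5 | (S)-(3-bromo-2-methylpropoxy)(tert-butyl)diphenylsilane | BrC[C@@H](C)CO[Si](c1ccccc1)(c1ccccc1)C(C)(C)C | intermediate
6 | 16-bromohexadecan-1-ol | OCCCCCCCCCCCCCCCCBr | starting material
7 | 2-[(16-bromohexadecyl)oxy]oxane | BrCCCCCCCCCCCCCCCCOC1CCCCO1 | intermediate
8 | tert-butyl{[(2R)-2-methyl-19-(oxan-2-yloxy)nonadecyl]oxy}diphenylsilane | CC(C)(C)[Si](c1ccccc1)(c1ccccc1)OC[C@H](C)CCCCCCCCCCCCCCCCCOC1CCCCO1 | intermediate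
9 | (2R)-2-methyl-19-(oxan-2-yloxy)nonadecan-1-ol | OC[C@H](C)CCCCCCCCCCCCCCCCCOC1CCCCO1 | intermediate
10 | (2R)-2-methyl-19-(oxan-2-yloxy)nonadecyl 4-methylbenzenesulfonate | Cc1ccc(cc1)S(=O)(=O)OC[C@H](C)CCCCCCCCCCCCCCCCCOC1CCCCO1 | intermediate
11 | 2-{[(18S)-18-methylicosyl]oxy}oxane | CC[C@H](C)CCCCCCCCCCCCCCCCCOC1CCCCO1 | intermediate
12 | (S)-18-methylicosan-1-ol | CC[C@H](C)CCCCCCCCCCCCCCCCCO | intermediate
13 | 2,3-dihydroxybenzoic acid | OC(=O)c1cccc(O)c1O | starting material
14 | benzyl 2,3-bis(benzyloxy)benzoate | O=C(OCc1ccccc1)c1cccc(OCc2ccccc2)c1OCc1ccccc1 | intermediate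
15 | 2,3-bis(benzyloxy)benzoic acid | OC(=O)c1cccc(OCc2ccccc2)c1OCc1ccccc1 | intermediate
16 | (S)-18-methylicosyl 2,3-bis(benzyloxy)benzoate | CC[C@H](C)CCCCCCCCCCCCCCCCCOC(=O)c1cccc(OCc2ccccc2)c1OCc1ccccc1 | intermediate
17 | Gentiside H, (S)-18-methylicosyl 2,3-dihydroxybenzoate | CC[C@H](C)CCCCCCCCCCCCCCCCCOC(=O)c1cccc(O)c1O | target

**Step count**
Total steps: 14.
Longest linear sequence: 11 steps (1, 2, 3, 4, 6, 7, 8, 9, 10, 13, 14).

**Three steps most likely to fail, with fallbacks**
1. Step 1 (lipase desymmetrisation): the ee may be insufficient, or 2 may racemise by 1,3-acyl migration before silylation. Fallback: set the centre by ene-reductase (Old Yellow Enzyme family, NADPH with glucose dehydrogenase recycling) reduction of achiral methyl 2-(hydroxymethyl)acrylate to (R)-Roche ester, which has no migration pathway. Then PMB-protect the OH, reduce the ester with LiAlH4, silylate with TBDPSCl and remove PMB with DDQ to reach the same alcohol 4.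
2. Step 6 (Grignard formation from 5 and Cu-catalysed sp3–sp3 coupling): Wurtz homocoupling or incomplete coupling is possible. Fallback: convert 4 to the iodide and then the phosphonium salt, run a Wittig olefination with 16-(oxan-2-yloxy)hexadecanal, and saturate the alkene with diimide to give 8.
3. Step 9 (cuprate displacement at the β-branched tosylate): the reaction may be sluggish or give elimination or reduction products. Fallback: oxidise 9 with Dess–Martin periodinane to the α-methyl aldehyde, methylenate immediately with Ph3P=CH2 at low temperature, and reduce the terminal alkene with diimide (TsNHNH2, NaOAc) to give 11. The ee must be rechecked because the aldehyde is epimerisable.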